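# Proposed synthesis of tauranin by diazoketone cyclopropanation and cyclopropane cleavage

## Analysis of the target

Tauranin (29) is a drimane sesquiterpene joined through a methylene bridge (C11) to a 2-hydroxy-1,4-benzoquinone that also carries a hydroxymethyl group. The carbocyclic half is a trans-fused decalin with a gem-dimethyl group at C4, an angular methyl group on the quaternary carbon C10 and an exocyclic C8=C12 alkene. The three stereocenters C5, C10 and C9 are contiguous (4aS, 8aS and 1S in the numbering of the systematic name). H-5 is trans to the C10 methyl group, and the C9 side chain is equatorial, on the same face as that methyl group. The sensitive groups are the hydroxyquinone (base, nucleophiles, reductants), the primary benzylic alcohol and the 1,1-disubstituted alkene. Under acid this alkene moves into the ring or is captured by an ortho phenolic oxygen to give a chromane. The main difficulties are the quaternary stereocenter C10 next to the neopentyl-type carbons C5 and C9, the attachment of the arylmethyl unit at the hindered C9, and the order of the last unmasking steps. The strategy rests on one feature: C5 and C6 can be held as an exocyclic alkene between the quaternary carbons C4 and C10. A carbene at C7, tethered to C10 through C8 and C9, can add across this alkene and so close ring B at C6–C7. The extra C5–C7 bond is not part of the target and is removed in a strain-releasing step that leaves the C8 carbonyl and a C6=C7 alkene, which are what the C9 alkylation and the C8 methylenation need.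

## Retrosynthetic reasoning

**Quinone.** The hydroxyquinone of 29 is traced back to the resorcinol 28. The two phenolic oxygens flank the benzylic carbon symmetrically, so oxidation at either free ring position gives the same 2-hydroxy-1,4-quinone and no regiochemical question arises. The oxidation is placed last because the quinone would not survive enolates, ylides or thiolates. Resorcinol 28 comes from the dimethyl ether 27 and its silyl ether 26. The forward ether cleavage must be non-acidic, because acid would join a free phenol to C8.

**Exocyclic alkene and C9.** The C8=C12 bond of 26 is cut to the C8 ketone 25 (carbonyl methylenation). The ketone also gives control of C9: in 25 the arylmethyl group can be brought to the equatorial 9β position by enolate equilibration of the epimer mixture 24. Ketone 24 comes from enone 23 by saturation of C6=C7.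

**C9–C11 bond.** Enone 23 is cut between C9 and C11 into the bicyclic enone 15 (used as its α′-enolate 22) and the benzylic bromide 21. The cut is made here because in 15 the only sp3 α-carbon is C9, the other α-position being part of the C6=C7 alkene, so the enolate is formed at one site only. In the saturated ketone the unhindered C7 would react first. Bromide 21 is traced through alcohol 20 and aldehyde 19 to the silyl ether 17 of 3,5-dimethoxybenzyl alcohol (16). The carbon between the two methoxy groups is introduced by directed lithiation (aryllithium 18).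

**Ring B (key disconnection).** Enone 15 is the product of acid cleavage of the C5–C7 bond of the tricyclic cyclopropyl ketone 13, which passes through the deconjugated enone 14. Ketone 13 is cut at C6–C7 and C5–C7 to the diazoketone 12. The forward step is a carbene [2+1] addition. It closes a five-membered ketone ring, the easiest ring size for such an addition, on a substrate with no arene or heteroatom to divert the carbene. The later cleavage must break C5–C7 (tertiary cation at C5) and not C6–C7.

**Diazoketone.** Compound 12 comes from acid 10 through its chloride 11 by one-carbon diazo homologation, acid 10 from aldehyde 9, and 9 from diene 7 by cleavage of the terminal alkene through diol 8. The hindered exocyclic alkene of 7 has to be left alone. Diene 7 comes from the tertiary alcohol 6 by dehydration. Only methyl hydrogens are available for elimination, so the alkene can form only in the exocyclic position. Alcohol 6 comes from ketone 5 by methyl addition.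

**C10.** Ketone 5 is traced to the allyl enol carbonate 4, made from 2,2,6-trimethylcyclohexanone (1) and allyl chloroformate (2) through enolate 3. The catalytic decarboxylative allylation sets the only stereocenter that is bought with a chiral reagent, and every later stereocenter is derived from it.

## Alternatives that were turned down

**Alternative 1:** Conjugate addition with enolate trapping on a preformed ring-B enone.
- Disconnection: C9–C11 and C10–C1 are cut on an enantiopure cyclohexenone that carries an oxygen substituent at C8.
- Forward key step: an arylmethylcopper reagent adds to C9 anti to the C8 benzyloxy group. The C10 enolate is then captured by a silyl-substituted vinyl ketone on the face away from the new substituent, giving the trisubstituted cyclohexanone A1.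
- For: the arene, C9 and the quaternary C10 arrive in one three-component step. C9 is set kinetically with the correct sense, so no later epimerisation is needed, and the arene enters as a nucleophile. On these two points it is stronger than the chosen route.
- Against: capture of a trisubstituted enolate by a Michael acceptor to form a quaternary carbon next to a new tertiary one is slow and competes with proton transfer. Benzylic copper reagents from electron-rich benzylic halides tend to homocouple. Ring A is still missing after A1: it needs aldol closure, gem-dimethylation at C4, trans-selective reduction to set C5, removal of the C3 carbonyl, and conversion of the C8 benzyloxy group into the ketone. The chiral enone needs its own synthesis.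
- Comparison: the chosen route buys ring A with its gem-dimethyl group in compound 1, sets C10 by catalyst control, and needs no deoxygenation.

**Alternative 2:** Ring expansion of a squarate-derived cyclobutenone to the oxygenated ring.
- Disconnection: C5′–C6′ inside the six-membered oxygenated ring.
- Forward key step: heating a 4-alkenyl-4-hydroxycyclobutenone opens the four-membered ring to a dienylketene. 6π-Electrocyclisation and tautomerisation then give the hydroquinone A2.
- For: all three ring oxygens and both carbon substituents are placed without regiochemical doubt under neutral thermal conditions, and no Teuber oxidation of a late intermediate is needed. On control of the oxygenation pattern it is as strong as or stronger than the chosen route.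
- Against: it does not address the drimane half. C5, C9, C10 and the exocyclic alkene must come from a separate synthesis, and a drimanylmethyl-substituted alkenyl metal reagent must be added to the four-membered ring. After A2 the route still needs oxidation to the quinone, cleavage of the methyl vinylogous ester and removal of the 4-methoxybenzyl ether. Oxidative removal of that ether collides with the hydroquinone, and acidic removal collides with the alkene.
- Comparison: the chosen route gets the same oxygen pattern from the symmetry of resorcinol 28 in one oxidation and puts its effort into the carbocycle.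

**Alternative 3:** Amine-catalysed intramolecular Diels–Alder reaction forming both carbocycles.
- Disconnection: C5–C10 and C6–C7.
- Forward key step: a chiral imidazolidinone converts the C6 enal into an iminium ion. The C5=C6 dienophile adds across the C7=C8–C9=C10 diene and gives the trans-fused octalin aldehyde A3.
- For: two rings, two C–C bonds and the C5/C10 ring fusion are made in one catalytic asymmetric step with the arene already attached. On convergence and on direct control of the ring fusion it is stronger than the chosen route, which sets C5 only after the key step.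
- Against: the diene is substituted at C8, C9 and C10, so the s-cis conformer is strained. The dienophile carbon C5 is attached to the quaternary C4, and the cycloaddition must create the quaternary C10 next to it. A3 carries a formyl group at C6 that has to be excised. Its alkene is the tetrasubstituted C8=C9, so C9 and the exocyclic alkene still require a stereoselective reductive allylic transposition. The acyclic triene with defined alkene geometry is itself demanding.
- Comparison: the chosen route closes an unstrained five-membered ring with a π-selective carbenoid on a substrate made by routine steps. Its only superfluous element is the temporary C5–C7 bond, and removing that bond produces the enone needed for the C9 alkylation.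

Key step: step 8

## Remarks before the steps

- Carbon labels C1–C12 follow drimane numbering: ring A is C1–C5 and C10, ring B is C5–C10, C11 is the benzylic methylene and C12 the exocyclic methylene carbon. Primed labels refer to the oxygenated six-membered ring.
- Assumption: (R)-t-Bu-PHOX is taken to give the (R)-ketone 5, by analogy with the parent 2-allyl-2-methylcyclohexanone case, in which the (S)-ligand gives the (S)-ketone. If the sense is the reverse, the other ligand enantiomer is used.
- The C10 descriptor changes from R (compounds 5–15) to S (compounds 23–29) because the CIP priorities change; the centre is not inverted.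

## Route

Step 1
Reactants: 1 2,2,6-trimethylcyclohexan-1-one; 2 prop-2-en-1-yl carbonochloridate (allyl chloroformate)
Product: 4 prop-2-en-1-yl 2,6,6-trimethylcyclohex-1-en-1-yl carbonate, via lithium enolate 3 (not isolated)
Conditions: LiN(SiMe3)2, THF, −78 → 0 °C; then 2, −78 → 23 °C
Reagents that add atoms: lithium bis(trimethylsilyl)amide, [Li]N([Si](C)(C)C)[Si](C)(C)C (lithium of intermediate 3 only)
Why: Only C6 of 1 carries an α-hydrogen, so a single, fully substituted enolate 3 forms; the hard chloroformate reacts at oxygen of this hindered enolate (O-acylation to the enol carbonate).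

Step 2
Reactants: 4 prop-2-en-1-yl 2,6,6-trimethylcyclohex-1-en-1-yl carbonate
Product: 5 (6R)-2,2,6-trimethyl-6-(prop-2-en-1-yl)cyclohexan-1-one
Conditions: Pd2(dba)3 (2.5 mol %, zerovalent palladium), (R)-t-Bu-PHOX (6 mol %), THF, 25 °C
Reagents that add atoms: none
Why: Tsuji-type decarboxylative asymmetric allylic alkylation: oxidative addition to the allyl carbonate and loss of CO2 give a π-allylpalladium enolate pair, and C–C bond formation inside the chiral P,N-ligand sphere creates the quaternary C10 with the R configuration; the enolate can only be generated at this carbon, so regiochemistry is fixed.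

Step 3
Reactants: 5 (6R)-2,2,6-trimethyl-6-(prop-2-en-1-yl)cyclohexan-1-one
Product: 6 (6R)-1,2,2,6-tetramethyl-6-(prop-2-en-1-yl)cyclohexan-1-ol as a mixture of C1 epimers
Conditions: MeMgBr, THF, 0 → 23 °C; aq. NH4Cl
Reagents that add atoms: methylmagnesium bromide, C[Mg]Br
Why: Grignard 1,2-addition to a ketone with no α-hydrogen on either side, so enolisation cannot compete despite the hindrance; the new carbinol centre is removed in step 4 and its configuration is irrelevant.

Step 4
Reactants: 6 (6R)-1,2,2,6-tetramethyl-6-(prop-2-en-1-yl)cyclohexan-1-ol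
Product: 7 (1R)-1,3,3-trimethyl-2-methylidene-1-(prop-2-en-1-yl)cyclohexane
Conditions: SOCl2, pyridine, 0 °C
Reagents that add atoms: none
Why: Dehydration through the chlorosulfite with base-mediated E2 elimination; both ring neighbours of the carbinol carbon are quaternary, so the only β-hydrogens are on the methyl group and only the exocyclic alkene can form, while the cold, pyridine-buffered medium disfavours ionisation and methyl migration.

Step 5
Reactants: 7 (1R)-1,3,3-trimethyl-2-methylidene-1-(prop-2-en-1-yl)cyclohexane
Product: 9 2-[(1R)-1,3,3-trimethyl-2-methylidenecyclohexyl]acetaldehyde, via terminal diol 8 (not isolated)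
Conditions: OsO4 (2 mol %), N-methylmorpholine N-oxide, acetone/H2O, 0 °C, stopped when 7 is consumed; then NaIO4, THF/H2O, 23 °C
Reagents that add atoms: N-methylmorpholine N-oxide, C[N+]1([O-])CCOCC1; water, O
Why: Upjohn dihydroxylation followed by periodate glycol cleavage; the monosubstituted allyl alkene is open to the bulky osmium reagent, whereas both faces of the exocyclic C5=C6 alkene are screened by the quaternary carbons C4 and C10, so site selectivity is steric.

Step 6
Reactants: 9 2-[(1R)-1,3,3-trimethyl-2-methylidenecyclohexyl]acetaldehyde
Product: 10 2-[(1R)-1,3,3-trimethyl-2-methylidenecyclohexyl]acetic acid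
Conditions: NaClO2, NaH2PO4, 2-methylbut-2-ene, t-BuOH/H2O, 23 °C
Reagents that add atoms: sodium chlorite, [Na+].[O-]Cl=O
Why: Pinnick oxidation; chlorite oxidises only the aldehyde, and the hypochlorous acid by-product is trapped by the sacrificial alkene so that the ring alkene is not chlorinated.

Step 7
Reactants: 10 2-[(1R)-1,3,3-trimethyl-2-methylidenecyclohexyl]acetic acid
Product: 12 1-diazo-3-[(1R)-1,3,3-trimethyl-2-methylidenecyclohexyl]propan-2-one, via acid chloride 11 (not isolated)
Conditions: (COCl)2, DMF (cat.), CH2Cl2, 0 °C, then evaporation; CH2N2 (3 equiv), Et2O, 0 °C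
Reagents that add atoms: oxalyl chloride, O=C(Cl)C(=O)Cl (chlorine of intermediate 11 only); diazomethane, C=[N+]=[N-]
Why: Acid chloride formation followed by C-acylation of diazomethane (first stage of the Arndt–Eistert sequence); excess diazomethane consumes the HCl so that no chloromethyl ketone forms, and the volatile HCl of the first stage is removed cold before it can lactonise the acid onto C5.

Step 8
Reactants: 12 1-diazo-3-[(1R)-1,3,3-trimethyl-2-methylidenecyclohexyl]propan-2-one
Product: 13 (1R,3S,6R)-6,10,10-trimethyltricyclo[4.4.0.0^{1,3}]decan-4-one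
Conditions: Rh2(OAc)4 (1 mol %), CH2Cl2, 40 °C, slow addition of 12 to a final concentration of about 0.01 M
Reagents that add atoms: none
Why: Rh2(OAc)4 (divalent rhodium) takes up the diazo carbon of 12, N2 leaves, and the electrophilic rhodium carbenoid at C7 adds to the C5=C6 π bond in a concerted but asynchronous [2+1] step in which the bond from C7 to the unhindered methylene C6 leads and the bond to C5 closes as positive charge builds at that tertiary carbon. The closest known reaction type is the intramolecular cyclopropanation of γ,δ-unsaturated α-diazoketones to bicyclo[3.1.0]hexan-2-ones. The cyclopropane (C5–C6–C7) closes by this carbene addition, and the five-membered ketone ring (C5–C10–C9–C8–C7) closes in the exo sense through the three-atom tether, with C6 outside it. C5 and C7 are controlled by C10: the tether reaches the alkene only when C9 is axial on the cyclohexane chair, so the carbenoid is delivered to that face and the bicyclo[3.1.0] unit is necessarily cis-fused, which should give the single isomer with the cyclopropane methylene syn to the C10 methyl group. Both new stereocenters are temporary (C7 becomes sp2 and C5 is reset in step 9), so only the constitution matters. The selectivity needed is addition to the π bond in preference to 1,5 C–H insertion at C1–H or the C10 methyl group and to carbene dimerisation. It is secured by the proximity and nucleophilicity of the 1,1-disubstituted alkene in the reactive conformer, by the moderate electrophilicity of the carboxylate-ligated carbenoid, and by slow addition at high dilution; no arene is present to compete.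

Step 9
Reactants: 13 (1R,3S,6R)-6,10,10-trimethyltricyclo[4.4.0.0^{1,3}]decan-4-one
Product: 15 (4aS,8aR)-5,5,8a-trimethyl-4a,5,6,7,8,8a-hexahydronaphthalen-2(1H)-one, via deconjugated enone 14 (not isolated)
Conditions: TsOH·H2O (0.5 equiv), benzene, 80 °C
Reagents that add atoms: none
Why: Acid-catalysed cleavage of a cyclopropyl ketone: protonation of the carbonyl breaks C5–C7 and not C6–C7 because only the former gives a tertiary cation, and loss of a C6 proton (C4 and C10 carry none) gives the dienol and then 14, so ring B emerges six-membered with the carbonyl at C8. Continued acid equilibrates 14 to the conjugated enone by γ-protonation at C5 on the face opposite the axial C10 and C4β methyl groups, which should set the trans ring fusion; the non-nucleophilic sulfonate avoids halide opening at C6.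

Step 10
Reactants: 16 (3,5-dimethoxyphenyl)methanol
Product: 17 [(3,5-dimethoxyphenyl)methoxy]tri(propan-2-yl)silane
Conditions: i-Pr3SiCl, imidazole, DMF, 23 °C
Reagents that add atoms: chlorotri(propan-2-yl)silane, CC(C)[Si](Cl)(C(C)C)C(C)C
Why: Silylation of the primary benzylic alcohol; the bulky silyl ether is chosen to survive n-BuLi, the enolate alkylation, methoxide and the ylide.

Step 11
Reactants: 17 [(3,5-dimethoxyphenyl)methoxy]tri(propan-2-yl)silane
Product: 19 2,6-dimethoxy-4-({[tri(propan-2-yl)silyl]oxy}methyl)benzaldehyde, via aryllithium 18 (not isolated)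
Conditions: n-BuLi, THF, 0 °C; then DMF, 0 → 23 °C; aq. NH4Cl
Reagents that add atoms: n-butyllithium, [Li]CCCC (lithium of intermediate 18 only); N,N-dimethylformamide, CN(C)C=O
Why: Directed ortho-metalation: the ring position between the two methoxy groups is activated by both and is lithiated selectively; formylation of the aryllithium with DMF then installs the future C11.

Step 12
Reactants: 19 2,6-dimethoxy-4-({[tri(propan-2-yl)silyl]oxy}methyl)benzaldehyde
Product: 20 [2,6-dimethoxy-4-({[tri(propan-2-yl)silyl]oxy}methyl)phenyl]methanol
Conditions: NaBH4, MeOH, 0 °C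
Reagents that add atoms: none
Why: Borohydride reduction of the aldehyde; nothing else in the molecule is reducible under these conditions.

Step 13
Reactants: 20 [2,6-dimethoxy-4-({[tri(propan-2-yl)silyl]oxy}methyl)phenyl]methanol
Product: 21 {[4-(bromomethyl)-3,5-dimethoxyphenyl]methoxy}tri(propan-2-yl)silane
Conditions: CBr4, PPh3, CH2Cl2, 0 °C; used at once
Reagents that add atoms: carbon tetrabromide, BrC(Br)(Br)Br
Why: Appel bromination under neutral conditions, which spares the silyl ether; the electron-rich benzylic bromide is labile and is therefore carried directly into step 14.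

Step 14
Reactants: 15 (4aS,8aR)-5,5,8a-trimethyl-4a,5,6,7,8,8a-hexahydronaphthalen-2(1H)-one; 21 {[4-(bromomethyl)-3,5-dimethoxyphenyl]methoxy}tri(propan-2-yl)silane
Product: 23 (4aS,8aS)-1-{[2,6-dimethoxy-4-({[tri(propan-2-yl)silyl]oxy}methyl)phenyl]methyl}-5,5,8a-trimethyl-4a,5,6,7,8,8a-hexahydronaphthalen-2(1H)-one as a mixture of C9 epimers, via lithium dienolate 22 (not isolated)
Conditions: LiN(i-Pr)2, THF, −78 °C; then 21, DMPU, −78 → −20 °C
Reagents that add atoms: lithium diisopropylamide, [Li]N(C(C)C)C(C)C (lithium of intermediate 22 only)
Why: Kinetic α′-deprotonation of the enone gives the cross-conjugated enolate 22 at C9, the only sp3 α-carbon, and SN2 alkylation with the activated benzylic bromide forms C9–C11; attack anti to the axial C10 methyl group is expected to favour the 9α epimer, which is corrected in step 16.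

Step 15
Reactants: 23 (4aS,8aS)-1-{[2,6-dimethoxy-4-({[tri(propan-2-yl)silyl]oxy}methyl)phenyl]methyl}-5,5,8a-trimethyl-4a,5,6,7,8,8a-hexahydronaphthalen-2(1H)-one
Product: 24 (4aS,8aS)-1-{[2,6-dimethoxy-4-({[tri(propan-2-yl)silyl]oxy}methyl)phenyl]methyl}-5,5,8a-trimethyloctahydronaphthalen-2(1H)-one as a mixture of C9 epimers
Conditions: H2 (1 atm), Pd/C, EtOAc, 23 °C
Reagents that add atoms: none
Why: Heterogeneous hydrogenation of the disubstituted C6=C7 enone alkene; no stereocenter is created, and the aryl ethers and the silyl ether are stable under neutral conditions.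

Step 16
Reactants: 24 (4aS,8aS)-1-{[2,6-dimethoxy-4-({[tri(propan-2-yl)silyl]oxy}methyl)phenyl]methyl}-5,5,8a-trimethyloctahydronaphthalen-2(1H)-one
Product: 25 (1R,4aS,8aS)-1-{[2,6-dimethoxy-4-({[tri(propan-2-yl)silyl]oxy}methyl)phenyl]methyl}-5,5,8a-trimethyloctahydronaphthalen-2(1H)-one
Conditions: NaOMe, MeOH, 65 °C
Reagents that add atoms: none
Why: Base-mediated epimerisation through the C8–C9 enolate; under thermodynamic control the arylmethyl group should take the equatorial 9β position, as in the natural drimanes, because the axial alternative suffers 1,3-diaxial contacts with H-5 and H-7.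

Step 17
Reactants: 25 (1R,4aS,8aS)-1-{[2,6-dimethoxy-4-({[tri(propan-2-yl)silyl]oxy}methyl)phenyl]methyl}-5,5,8a-trimethyloctahydronaphthalen-2(1H)-one
Product: 26 {[3,5-dimethoxy-4-{[(1S,4aS,8aS)-5,5,8a-trimethyl-2-methylidenedecahydronaphthalen-1-yl]methyl}phenyl]methoxy}tri(propan-2-yl)silane
Conditions: Ph3PCH3Br, KOt-Bu, toluene, 90 °C
Reagents that add atoms: methyltriphenylphosphonium bromide, C[P+](c1ccccc1)(c1ccccc1)c1ccccc1.[Br-]
Why: Wittig methylenation of the hindered C8 ketone with the ylide generated by KOt-Bu in hot toluene; C9 already has its thermodynamic configuration, so reversible enolisation by the basic ylide does no harm.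

Step 18
Reactants: 26 {[3,5-dimethoxy-4-{[(1S,4aS,8aS)-5,5,8a-trimethyl-2-methylidenedecahydronaphthalen-1-yl]methyl}phenyl]methoxy}tri(propan-2-yl)silane
Product: 27 [3,5-dimethoxy-4-{[(1S,4aS,8aS)-5,5,8a-trimethyl-2-methylidenedecahydronaphthalen-1-yl]methyl}phenyl]methanol
Conditions: n-Bu4NF, THF, 23 °C
Reagents that add atoms: none
Why: Fluoride cleavage of the Si–O bond; the conditions are non-acidic, so the exocyclic alkene is untouched.

Step 19
Reactants: 27 [3,5-dimethoxy-4-{[(1S,4aS,8aS)-5,5,8a-trimethyl-2-methylidenedecahydronaphthalen-1-yl]methyl}phenyl]methanol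
Product: 28 5-(hydroxymethyl)-2-{[(1S,4aS,8aS)-5,5,8a-trimethyl-2-methylidenedecahydronaphthalen-1-yl]methyl}benzene-1,3-diol
Conditions: NaSEt (excess), DMF, 140 °C, under argon; aq. NH4Cl
Reagents that add atoms: none
Why: SN2 dealkylation of both aryl methyl ethers by thiolate; the medium is never acidic, so the phenols cannot add to C8 and the alkene cannot migrate, and the excess reagent and temperature serve to cleave the second ether of the intermediate phenoxide.

Step 20
Reactants: 28 5-(hydroxymethyl)-2-{[(1S,4aS,8aS)-5,5,8a-trimethyl-2-methylidenedecahydronaphthalen-1-yl]methyl}benzene-1,3-diol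
Product: 29 3-hydroxy-5-(hydroxymethyl)-2-{[(1S,4aS,8aS)-5,5,8a-trimethyl-2-methylidenedecahydronaphthalen-1-yl]methyl}cyclohexa-2,5-diene-1,4-dione (tauranin)
Conditions: (KSO3)2NO (Fremy's salt, 2.5 equiv), KH2PO4 buffer, acetone/H2O, 0 → 23 °C
Reagents that add atoms: dipotassium nitrosodisulfonate, [K+].[K+].[O]N(S(=O)(=O)[O-])S(=O)(=O)[O-]
Why: Teuber oxidation: the nitroxyl radical abstracts a phenolic hydrogen and a second equivalent adds at the free carbon para to that oxygen, and loss of imidodisulfonate gives the 1,4-quinone with the other phenol left as the hydroxyl group; the two free ring positions are equivalent by symmetry, so only one product can form, and the near-neutral buffer spares the alkene and the benzylic alcohol.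

## Compound list

1 | 2,2,6-trimethylcyclohexan-1-one | CC1CCCC(C)(C)C1=O | starting material
2 | prop-2-en-1-yl carbonochloridate (allyl chloroformate) | C=CCOC(Cl)=O | starting material
3 | lithium 2,6,6-trimethylcyclohex-1-en-1-olate | [Li+].[O-]C1=C(C)CCCC1(C)C | intermediate
4 | prop-2-en-1-yl 2,6,6-trimethylcyclohex-1-en-1-yl carbonate | C=CCOC(=O)OC1=C(C)CCCC1(C)C | intermediate
5 | (6R)-2,2,6-trimethyl-6-(prop-2-en-1-yl)cyclohexan-1-one | O=C1C(C)(C)CCC[C@]1(C)CC=C | intermediate
6 | (6R)-1,2,2,6-tetramethyl-6-(prop-2-en-1-yl)cyclohexan-1-ol (C1 epimers) | CC1(O)C(C)(C)CCC[C@]1(C)CC=C | intermediate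
7 | (1R)-1,3,3-trimethyl-2-methylidene-1-(prop-2-en-1-yl)cyclohexane | C=C1C(C)(C)CCC[C@]1(C)CC=C | intermediate
8 | 3-[(1R)-1,3,3-trimethyl-2-methylidenecyclohexyl]propane-1,2-diol (C2 epimers) | C=C1C(C)(C)CCC[C@]1(C)CC(O)CO | intermediate
9 | 2-[(1R)-1,3,3-trimethyl-2-methylidenecyclohexyl]acetaldehyde | C=C1C(C)(C)CCC[C@]1(C)CC=O | intermediate
10 | 2-[(1R)-1,3,3-trimethyl-2-methylidenecyclohexyl]acetic acid | C=C1C(C)(C)CCC[C@]1(C)CC(=O)O | intermediate
11 | 2-[(1R)-1,3,3-trimethyl-2-methylidenecyclohexyl]acetyl chloride | C=C1C(C)(C)CCC[C@]1(C)CC(=O)Cl | intermediate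
12 | 1-diazo-3-[(1R)-1,3,3-trimethyl-2-methylidenecyclohexyl]propan-2-one | C=C1C(C)(C)CCC[C@]1(C)CC(=O)C=[N+]=[N-] | intermediate
13 | (1R,3S,6R)-6,10,10-trimethyltricyclo[4.4.0.0^{1,3}]decan-4-one (cyclopropane C5–C6–C7, carbonyl at C8, cyclopropane CH2 syn to the C10 methyl group) | O=C1C[C@@]2(C)CCCC(C)(C)[C@]23C[C@H]13 | intermediate
14 | (8aR)-5,5,8a-trimethyl-3,5,6,7,8,8a-hexahydronaphthalen-2(1H)-one (C5=C6 alkene) | O=C1CC=C2C(C)(C)CCC[C@]2(C)C1 | intermediate
15 | (4aS,8aR)-5,5,8a-trimethyl-4a,5,6,7,8,8a-hexahydronaphthalen-2(1H)-one (trans-fused, C6=C7 alkene) | O=C1C=C[C@H]2C(C)(C)CCC[C@]2(C)C1 | intermediate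
16 | (3,5-dimethoxyphenyl)methanol | COc1cc(CO)cc(OC)c1 | starting material
17 | [(3,5-dimethoxyphenyl)methoxy]tri(propan-2-yl)silane | COc1cc(CO[Si](C(C)C)(C(C)C)C(C)C)cc(OC)c1 | intermediate
18 | [2,6-dimethoxy-4-({[tri(propan-2-yl)silyl]oxy}methyl)phenyl]lithium | COc1cc(CO[Si](C(C)C)(C(C)C)C(C)C)cc(OC)c1[Li] | intermediate
19 | 2,6-dimethoxy-4-({[tri(propan-2-yl)silyl]oxy}methyl)benzaldehyde | COc1cc(CO[Si](C(C)C)(C(C)C)C(C)C)cc(OC)c1C=O | intermediate
20 | [2,6-dimethoxy-4-({[tri(propan-2-yl)silyl]oxy}methyl)phenyl]methanol | COc1cc(CO[Si](C(C)C)(C(C)C)C(C)C)cc(OC)c1CO | intermediate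
21 | {[4-(bromomethyl)-3,5-dimethoxyphenyl]methoxy}tri(propan-2-yl)silane | COc1cc(CO[Si](C(C)C)(C(C)C)C(C)C)cc(OC)c1CBr | intermediate
22 | lithium 5,5,8a-trimethyl-4a,5,6,7,8,8a-hexahydronaphthalen-2-olate (C8=C9 and C6=C7, ring fusion as in 15) | [Li+].[O-]C=1C=C[C@H]2C(C)(C)CCC[C@]2(C)C=1 | intermediate
23 | (4aS,8aS)-1-{[2,6-dimethoxy-4-({[tri(propan-2-yl)silyl]oxy}methyl)phenyl]methyl}-5,5,8a-trimethyl-4a,5,6,7,8,8a-hexahydronaphthalen-2(1H)-one (C9 epimers, 9α expected to predominate; C9 left open in the SMILES) | O=C1C=C[C@H]2C(C)(C)CCC[C@]2(C)C1Cc1c(OC)cc(CO[Si](C(C)C)(C(C)C)C(C)C)cc1OC | intermediate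
24 | (4aS,8aS)-1-{[2,6-dimethoxy-4-({[tri(propan-2-yl)silyl]oxy}methyl)phenyl]methyl}-5,5,8a-trimethyloctahydronaphthalen-2(1H)-one (C9 epimers; C9 left open in the SMILES) | O=C1CC[C@H]2C(C)(C)CCC[C@]2(C)C1Cc1c(OC)cc(CO[Si](C(C)C)(C(C)C)C(C)C)cc1OC | intermediate
25 | (1R,4aS,8aS)-1-{[2,6-dimethoxy-4-({[tri(propan-2-yl)silyl]oxy}methyl)phenyl]methyl}-5,5,8a-trimethyloctahydronaphthalen-2(1H)-one (9β, equatorial arylmethyl) | O=C1CC[C@H]2C(C)(C)CCC[C@]2(C)[C@H]1Cc1c(OC)cc(CO[Si](C(C)C)(C(C)C)C(C)C)cc1OC | intermediate
26 | {[3,5-dimethoxy-4-{[(1S,4aS,8aS)-5,5,8a-trimethyl-2-methylidenedecahydronaphthalen-1-yl]methyl}phenyl]methoxy}tri(propan-2-yl)silane | C=C1CC[C@H]2C(C)(C)CCC[C@]2(C)[C@H]1Cc1c(OC)cc(CO[Si](C(C)C)(C(C)C)C(C)C)cc1OC | intermediate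
27 | [3,5-dimethoxy-4-{[(1S,4aS,8aS)-5,5,8a-trimethyl-2-methylidenedecahydronaphthalen-1-yl]methyl}phenyl]methanol | C=C1CC[C@H]2C(C)(C)CCC[C@]2(C)[C@H]1Cc1c(OC)cc(CO)cc1OC | intermediate
28 | 5-(hydroxymethyl)-2-{[(1S,4aS,8aS)-5,5,8a-trimethyl-2-methylidenedecahydronaphthalen-1-yl]methyl}benzene-1,3-diol | C=C1CC[C@H]2C(C)(C)CCC[C@]2(C)[C@H]1Cc1c(O)cc(CO)cc1O | intermediate
29 | 3-hydroxy-5-(hydroxymethyl)-2-{[(1S,4aS,8aS)-5,5,8a-trimethyl-2-methylidenedecahydronaphthalen-1-yl]methyl}cyclohexa-2,5-diene-1,4-dione (tauranin) | C=C1CC[C@H]2C(C)(C)CCC[C@]2(C)[C@H]1CC1=C(O)C(=O)C(CO)=CC1=O | target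

## Step count and risks

Total step count: 20. Longest linear sequence: 16 steps (steps 1–9 and 14–20, from 1 to 29). The arene branch from 16 is 4 steps to bromide 21.

**Step 8 (key step).** The most likely failure is diversion of the carbenoid into 1,5 C–H insertion at C1–H or the C10 methyl group, or into dimerisation, because the alkene is flanked by two quaternary carbons and reacts only from the conformer with C9 axial. The fallback keeps the same two bonds but changes the carbene precursor to a doubly stabilised diazo compound used under copper catalysis, where insertion into unactivated C–H bonds is not a usual pathway. It sets out from acid 10. Activation with 1,1′-carbonyldiimidazole and C-acylation of Mg(O2CCH2CO2t-Bu)2 would give tert-butyl 3-oxo-4-[(1R)-1,3,3-trimethyl-2-methylidenecyclohexyl]butanoate F1. Regitz diazo transfer (4-acetamidobenzenesulfonyl azide, Et3N, MeCN) would give tert-butyl 2-diazo-3-oxo-4-[(1R)-1,3,3-trimethyl-2-methylidenecyclohexyl]butanoate F2. Cu(acac)2 (copper bis(acetylacetonate), divalent copper) in toluene at 110 °C would close tert-butyl 6,10,10-trimethyl-4-oxotricyclo[4.4.0.0^{1,3}]decane-3-carboxylate F3, with the ring fusion as in 13. The acid treatment of step 9 would then cleave the tert-butyl ester, decarboxylate the β-keto acid and open the three-membered ring in one operation, so the fallback comes back to the route at enone 15.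

**Step 9.** Two things may go wrong: the equilibration of 14 to the conjugated enone may stay incomplete, and γ-protonation at C5 may show poor facial selectivity, because the thermodynamic preference for the trans fusion in this enone is argued and not certain. Methyl migration to the C5 cation is a lesser risk, since loss of the C6 proton gives a conjugated dienol. The fallback sets C5 by a radical hydrogenation instead of by protonation. It sets out from the deconjugated enone 14, which if necessary is regenerated from the isomer mixture by forming the extended dienolate with KOt-Bu and quenching with acetic acid. Hydrogen-atom-transfer hydrogenation (Mn(dpm)3, dpm = 2,2,6,6-tetramethylheptane-3,5-dionate, trivalent manganese; PhSiH3, t-BuOOH, i-PrOH, 23 °C) should deliver hydrogen to the tertiary C5 radical from the face opposite the two axial methyl groups and give the trans-fused (4aS,8aR)-5,5,8a-trimethyloctahydronaphthalen-2(1H)-one F4. Kinetic enolisation toward the unhindered C7 (LiN(i-Pr)2, Me3SiCl, THF, −78 °C) would give trimethyl{[(4aS,8aR)-5,5,8a-trimethyl-1,4,4a,5,6,7,8,8a-octahydronaphthalen-2-yl]oxy}silane F5. Saegusa–Ito oxidation (Pd(OAc)2, divalent palladium, MeCN) then restores C6=C7, and the fallback comes back to the route at 15.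

**Step 5.** The risk is loss of site selectivity, with osmylation of the exocyclic alkene alongside the allyl group; this is an electron-rich 1,1-disubstituted alkene and only steric shielding protects it. The fallback removes the competition by cleaving the allyl group before the second alkene exists. It sets out from ketone 5. Lemieux–Johnson cleavage (OsO4 cat., NaIO4, 2,6-lutidine, dioxane/H2O) would give 2-[(1R)-1,3,3-trimethyl-2-oxocyclohexyl]acetaldehyde F6. Selective acetalisation of the unhindered aldehyde (HC(OMe)3, pyridinium p-toluenesulfonate, MeOH) would give (6R)-6-(2,2-dimethoxyethyl)-2,2,6-trimethylcyclohexan-1-one F7. MeMgBr addition would give (6R)-6-(2,2-dimethoxyethyl)-1,2,2,6-tetramethylcyclohexan-1-ol F8, and SOCl2/pyridine would give (1R)-1-(2,2-dimethoxyethyl)-1,3,3-trimethyl-2-methylidenecyclohexane F9. Mild hydrolysis (pyridinium p-toluenesulfonate, acetone/H2O) returns to the route at aldehyde 9.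

**Step 14.** C-alkylation at C9, which lies next to the quaternary C10, may be slow. The labile bromide 21 would then decompose, or proton transfer would give the extended dienolate. The fallback replaces the SN2 step by a carbonyl addition. It sets out from enone 15 and aldehyde 19. Addition of dienolate 22 to 19 would give the aldol (4aS,8aS)-1-{[2,6-dimethoxy-4-({[tri(propan-2-yl)silyl]oxy}methyl)phenyl](hydroxy)methyl}-5,5,8a-trimethyl-4a,5,6,7,8,8a-hexahydronaphthalen-2(1H)-one F10. Mesylation and elimination (MeSO2Cl, Et3N; then DBU) would give the benzylidene dienone (4aS,8aS)-1-{[2,6-dimethoxy-4-({[tri(propan-2-yl)silyl]oxy}methyl)phenyl]methylidene}-5,5,8a-trimethyl-4a,5,6,7,8,8a-hexahydronaphthalen-2(1H)-one F11. Hydrogenation of both alkenes (H2, Pd/C, EtOAc) comes back to the route at ketone 24, whose C9 is then equilibrated in step 16.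

**Step 19.** The second demethylation may stall, because the phenoxide formed in the first one resists further attack by thiolate. The fallback oxidises at the mono-phenol stage. It sets out from 27. NaSEt (2 equiv) in DMF at 110 °C would give 5-(hydroxymethyl)-3-methoxy-2-{[(1S,4aS,8aS)-5,5,8a-trimethyl-2-methylidenedecahydronaphthalen-1-yl]methyl}phenol F12. Teuber oxidation with (KSO3)2NO para to the free phenol would give 5-(hydroxymethyl)-3-methoxy-2-{[(1S,4aS,8aS)-5,5,8a-trimethyl-2-methylidenedecahydronaphthalen-1-yl]methyl}cyclohexa-2,5-diene-1,4-dione F13. Hydrolysis of this vinylogous ester (LiOH, THF/H2O, 0 °C, then acidification to pH 4) comes back to the route at the target 29.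

## Further compounds

F1 | step 8 | tert-butyl 3-oxo-4-[(1R)-1,3,3-trimethyl-2-methylidenecyclohexyl]butanoate | C=C1C(C)(C)CCC[C@]1(C)CC(=O)CC(=O)OC(C)(C)C
F2 | step 8 | tert-butyl 2-diazo-3-oxo-4-[(1R)-1,3,3-trimethyl-2-methylidenecyclohexyl]butanoate | C=C1C(C)(C)CCC[C@]1(C)CC(=O)C(=[N+]=[N-])C(=O)OC(C)(C)C
F3 | step 8 | tert-butyl 6,10,10-trimethyl-4-oxotricyclo[4.4.0.0^{1,3}]decane-3-carboxylate (ring fusion as in 13) | O=C1C[C@@]2(C)CCCC(C)(C)[C@]23C[C@]13C(=O)OC(C)(C)C
F4 | step 9 | (4aS,8aR)-5,5,8a-trimethyloctahydronaphthalen-2(1H)-one | O=C1CC[C@H]2C(C)(C)CCC[C@]2(C)C1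
F5 | step 9 | trimethyl{[(4aS,8aR)-5,5,8a-trimethyl-1,4,4a,5,6,7,8,8a-octahydronaphthalen-2-yl]oxy}silane | C[Si](C)(C)OC1=CC[C@H]2C(C)(C)CCC[C@]2(C)C1
F6 | step 5 | 2-[(1R)-1,3,3-trimethyl-2-oxocyclohexyl]acetaldehyde | O=C1C(C)(C)CCC[C@]1(C)CC=O
F7 | step 5 | (6R)-6-(2,2-dimethoxyethyl)-2,2,6-trimethylcyclohexan-1-one | O=C1C(C)(C)CCC[C@]1(C)CC(OC)OC
F8 | step 5 | (6R)-6-(2,2-dimethoxyethyl)-1,2,2,6-tetramethylcyclohexan-1-ol (C1 epimers) | CC1(O)C(C)(C)CCC[C@]1(C)CC(OC)OC
F9 | step 5 | (1R)-1-(2,2-dimethoxyethyl)-1,3,3-trimethyl-2-methylidenecyclohexane | C=C1C(C)(C)CCC[C@]1(C)CC(OC)OC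
F10 | step 14 | (4aS,8aS)-1-{[2,6-dimethoxy-4-({[tri(propan-2-yl)silyl]oxy}methyl)phenyl](hydroxy)methyl}-5,5,8a-trimethyl-4a,5,6,7,8,8a-hexahydronaphthalen-2(1H)-one (diastereomer mixture) | O=C1C=C[C@H]2C(C)(C)CCC[C@]2(C)C1C(O)c1c(OC)cc(CO[Si](C(C)C)(C(C)C)C(C)C)cc1OC
F11 | step 14 | (4aS,8aS)-1-{[2,6-dimethoxy-4-({[tri(propan-2-yl)silyl]oxy}methyl)phenyl]methylidene}-5,5,8a-trimethyl-4a,5,6,7,8,8a-hexahydronaphthalen-2(1H)-one | O=C1C=C[C@H]2C(C)(C)CCC[C@]2(C)C1=Cc1c(OC)cc(CO[Si](C(C)C)(C(C)C)C(C)C)cc1OC
F12 | step 19 | 5-(hydroxymethyl)-3-methoxy-2-{[(1S,4aS,8aS)-5,5,8a-trimethyl-2-methylidenedecahydronaphthalen-1-yl]methyl}phenol | C=C1CC[C@H]2C(C)(C)CCC[C@]2(C)[C@H]1Cc1c(O)cc(CO)cc1OC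
F13 | step 19 | 5-(hydroxymethyl)-3-methoxy-2-{[(1S,4aS,8aS)-5,5,8a-trimethyl-2-methylidenedecahydronaphthalen-1-yl]methyl}cyclohexa-2,5-diene-1,4-dione | C=C1CC[C@H]2C(C)(C)CCC[C@]2(C)[C@H]1CC1=C(OC)C(=O)C(CO)=CC1=O
A1 | alternative 1 | 4-(benzyloxy)-3-{[2,6-dimethoxy-4-({[tri(propan-2-yl)silyl]oxy}methyl)phenyl]methyl}-2-methyl-2-[3-oxo-2-(trimethylsilyl)butyl]cyclohexan-1-one (ring stereocenters as in the SMILES) | c1ccccc1CO[C@@H]1CCC(=O)[C@](C)(CC([Si](C)(C)C)C(C)=O)[C@H]1Cc1c(OC)cc(CO[Si](C(C)C)(C(C)C)C(C)C)cc1OC
A2 | alternative 2 | 2-methoxy-5-{[(4-methoxyphenyl)methoxy]methyl}-3-{[(1S,4aS,8aS)-5,5,8a-trimethyl-2-methylidenedecahydronaphthalen-1-yl]methyl}benzene-1,4-diol | C=C1CC[C@H]2C(C)(C)CCC[C@]2(C)[C@H]1Cc1c(O)cc(COCc2ccc(OC)cc2)c(O)c1OC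
A3 | alternative 3 | 3-({[tert-butyl(dimethyl)silyl]oxy}methyl)-4-{[2,6-dimethoxy-4-({[tri(propan-2-yl)silyl]oxy}methyl)phenyl]methyl}-4a,8,8-trimethyl-1,2,4a,5,6,7,8,8a-octahydronaphthalene-1-carbaldehyde (ring stereocenters as in the SMILES) | CC(C)(C)[Si](C)(C)OCC1=C(Cc3c(OC)cc(CO[Si](C(C)C)(C(C)C)C(C)C)cc3OC)[C@@]2(C)CCCC(C)(C)[C@@H]2[C@@H](C=O)C1
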